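The readings stem from a simulated flask with made-up constants; the scatter is artificial.

Units per chain per day: in that measure cedar and oak can be compared, since their charges agree and their times differ.

| flask | free monomer | initiator | remark | time |
|---|---|---|---|---|
| Thursday's | 0.32 M | 3.1 mM | run made earlier |  |
| Saturday's | 0.47 M | 3.1 mM | run made earlier |  |
| Tuesday's | 0.63 M | 6.2 mM | run made earlier |  |
| cedar | 0.63 M | 3.1 mM |  | 5.0 d |
| oak | 0.63 M | 3.1 mM |  | 2.5 d |

| run | time / d | monomer in chains / % |
|---|---|---|
| Thursday's | 1.25 | 51.3 |
| Thursday's | 2.50 | 38.0 |
| Thursday's | 4.00 | 22.3 |
| Thursday's | 5.00 | 12.1 |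
| Thursday's | 6.00 | 0.9 |
| Saturday's | 0.500 | 52.7 |
| Saturday's | 1.67 | 57.0 |
| Saturday's | 3.00 | 47.2 |
| Saturday's | 4.00 | 39.9 |
| Saturday's | 6.00 | 25.7 |
| Tuesday's | 0.500 | 73.0 |
| Tuesday's | 0.833 | 73.7 |
| Tuesday's | 1.67 | 69.6 |
| Tuesday's | 3.00 | 60.8 |
| Tuesday's | 6.00 | 43.3 |

(each reading ± 0.5 percentage points)

- the average divides the monomer in chains by the number of chains begun, living and dead together
- the numbers in the tables scatter with a standard deviation of 0.5 percentage points
- on the list of suspects stand: monomer in chains + living end -> free monomer + living end; free monomer -> uncatalysed product; free monomer + initiator -> living end + monomer in chains; free monomer + living end -> monomer in chains + living end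
- the earlier runs do not show the number of chains; that part of a forecast is a guess

- which of the two ends with the longer chains by the average number of monomer units in a chain (chains begun, living or dead) ("neither" if they lie within 10%) (cedar / oak / neither)
- average number of monomer units in a chain (chains begun, living or dead) at the end, cedar
- average number of monomer units in a chain (chains begun, living or dead) at the end, oak

The length, or number-average degree of polymerisation, is monomer in chains over chains begun, and its inputs do not weigh alike. A reading off by its scatter of 0.5 percentage points moves a length at Saturday's charge by 0.758 units. The initiator weighs differently: the runs do not show chains begun, so one chain per initiator charged, 3.1 mM, is a guess, and an error of 10% there moves each length by about 10% of itself.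

Over the later readings, monomer in chains falls nearly along a line: Saturday's loses 0.0337 M d⁻¹, Thursday's 0.0332 M d⁻¹, at the same initiator charge. Saturday's fall divided by chains begun, guessed at the initiator charge, is the shortening rate w, the units an average chain loses per day: 10.9 d⁻¹. So oak, read 2.50 d before cedar, should stand 27.2 units longer.

The level is a correction to the charge. At 2.5 d, Thursday's holds 0.198 M less in chains than the free monomer charged, and Saturday's, taken back along its line, 0.231 M less. Extended in a straight line along the charge, that shortfall becomes 0.266 M for oak. With the same guess for chains begun, my reckoning is oak 117 and cedar 90.1, oak being longer.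

The forecast says oak, with 96 for cedar and 127 for oak: "Dead chains still count, so oak ends longer."

The flask gives oak, with cedar at 90.4 and oak at 118, a gap of 27.3.

    monomer in chains + living end → free monomer + living end, rate k1*[living end] as long as [monomer in chains] is above zero (k = 0.0350 min⁻¹)
    free monomer → uncatalysed product (k = 5.50 × 10⁻⁴ min⁻¹)
    free monomer + initiator → living end + monomer in chains (k = 0.0370 L mol⁻¹ min⁻¹)
    free monomer + living end → monomer in chains + living end, rate k4*[living end]*[free monomer] (k = 0.640 L mol⁻¹ min⁻¹)

Oak's length moves by 11.8 at an initiator charge of 2.75 mM or 3.53 mM. Carried back from cedar's 90.4 at w, cedar at 30 h comes to 131, and the flask stood at 130.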